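## Retrosynthetic overview

1. The ketone is unmasked last, by oxidation of a silyl-protected carbinol, so the epimerisable α-methyl-β,γ-enone never meets base or heat.
2. The cyclohexadiene ring is formed last, by thermal disrotatory 6π-electrocyclisation of an (E,Z,E,E)-tetraenyl pyrone.
3. The tetraene comes from a late Stille union of two fragments of similar size: a pyrone-bearing (E,Z)-dienyl iodide (17 skeletal atoms) and an (E,E)-dienylstannane carrying the methyl stereocentre (12 skeletal atoms).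
4. The pyrone ring is formed first, from pentan-3-one, dimethyl carbonate and a propionyl Weinreb amide. It is then extended by vinylogous aldol–dehydration with (Z)-3-iodo-2-methylacrolein, made from propargyl alcohol.
5. The stannane comes from a Marshall propargylation of propanal with (R)-but-3-yn-2-yl mesylate, then two hydrozirconation–iodination cycles separated by a Sonogashira coupling with propyne.

Assumption: the given SMILES corresponds to the (1S,6R) ring and (4S) side-chain configuration; TBS = tert-butyldimethylsilyl; (R)-but-3-yn-2-ol, propyne and N-methoxy-N-methylpropanamide are taken as commercial.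

## Route

Step 1
Reactants: 1 (R)-but-3-yn-2-ol
Product: 2 (R)-but-3-yn-2-yl methanesulfonate
Conditions: MsCl, Et3N, CH2Cl2, −78 → 0 °C
Reagents that add atoms: methanesulfonyl chloride, CS(=O)(=O)Cl
Why: Mesylation (O-sulfonylation) leaves the C–O stereocentre untouched, so the (R) configuration is retained.

Step 2
Reactants: 2 (R)-but-3-yn-2-yl methanesulfonate; 3 propanal
Product: 5 (3R,4S)-4-methylhex-5-yn-3-ol, via allenylzinc mesylate 4 (not isolated)
Conditions: Pd(OAc)2 (5 mol %), PPh3 (5 mol %), Et2Zn (3 equiv), THF, −78 → −20 °C; aq NH4Cl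
Reagents that add atoms: none
Why: Marshall propargylation: zerovalent palladium opens 2 by anti SN2' attack, transmetalation gives the (P)-allenylzinc 4, and its cyclic SE2' addition to propanal forms the C–C bond with net inversion at the former carbinol carbon (sets the 4S methyl centre) and gives the anti 3R carbinol (the minor 3-epimer is removed on silica and would converge at the final oxidation anyway).

Step 3
Reactants: 5 (3R,4S)-4-methylhex-5-yn-3-ol
Product: 6 tert-butyldimethyl{[(3R,4S)-4-methylhex-5-yn-3-yl]oxy}silane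
Conditions: TBSCl, imidazole, DMF, rt
Reagents that add atoms: tert-butyldimethylsilyl chloride, CC(C)(C)[Si](C)(C)Cl
Why: Standard silyl ether protection of the secondary alcohol, which masks the future ketone through all organometallic steps.

Step 4
Reactants: 6 tert-butyldimethyl{[(3R,4S)-4-methylhex-5-yn-3-yl]oxy}silane
Product: 8 tert-butyldimethyl{[(3R,4S)-4-methylhept-5-yn-3-yl]oxy}silane, via lithium acetylide 7 (not isolated)
Conditions: n-BuLi, THF, −78 °C; MeI, −78 °C → rt
Reagents that add atoms: iodomethane, CI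
Why: Acetylide alkylation; only the terminal alkyne C–H is acidic enough for one equivalent of n-BuLi at −78 °C, so the propargylic stereocentre is not touched.

Step 5
Reactants: 8 tert-butyldimethyl{[(3R,4S)-4-methylhept-5-yn-3-yl]oxy}silane
Product: 10 tert-butyl{[(3R,4S,5E)-6-iodo-4-methylhept-5-en-3-yl]oxy}dimethylsilane, via alkenylzirconocene chloride 9 (not isolated)
Conditions: Cp2Zr(H)Cl (2.5 equiv), THF, 50 °C; I2, −20 °C
Reagents that add atoms: iodine, II
Why: Schwartz hydrozirconation–iodination: syn H–Zr addition with excess reagent equilibrates zirconium to the alkyne carbon next to the small methyl group, and iodinolysis with retention gives the (E)-2-iodoalkene.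

Step 6
Reactants: 10 tert-butyl{[(3R,4S,5E)-6-iodo-4-methylhept-5-en-3-yl]oxy}dimethylsilane; 11 propyne
Product: 12 tert-butyl{[(3R,4S,5E)-4,6-dimethylnon-5-en-7-yn-3-yl]oxy}dimethylsilane
Conditions: PdCl2(PPh3)2 (5 mol %), CuI (10 mol %), i-Pr2NH, THF, propyne (excess), 0 °C → rt
Reagents that add atoms: none
Why: Sonogashira coupling of the alkenyl iodide with a terminal alkyne proceeds with retention of the (E) geometry.

Step 7
Reactants: 12 tert-butyl{[(3R,4S,5E)-4,6-dimethylnon-5-en-7-yn-3-yl]oxy}dimethylsilane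
Product: 14 tert-butyl{[(3R,4S,5E,7E)-8-iodo-4,6-dimethylnona-5,7-dien-3-yl]oxy}dimethylsilane, via dienylzirconocene chloride 13 (not isolated)
Conditions: Cp2Zr(H)Cl (2.5 equiv), THF, 50 °C, dark; I2, −78 °C
Reagents that add atoms: iodine, II
Why: A second hydrozirconation–iodination, in which zirconium settles on the methyl-bearing alkyne terminus away from the branched alkenyl group, and syn addition plus retentive iodinolysis gives the (E,E)-2-iododiene (the trisubstituted alkene is inert to the reagent).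

Step 8
Reactants: 14 tert-butyl{[(3R,4S,5E,7E)-8-iodo-4,6-dimethylnona-5,7-dien-3-yl]oxy}dimethylsilane
Product: 16 tert-butyl{[(3R,4S,5E,7E)-4,6-dimethyl-8-(trimethylstannyl)nona-5,7-dien-3-yl]oxy}dimethylsilane, via dienyllithium 15 (not isolated)
Conditions: t-BuLi (2.1 equiv), Et2O, −78 °C; Me3SnCl, −78 °C → rt
Reagents that add atoms: chlorotrimethylstannane, C[Sn](C)(C)Cl
Why: Lithium–iodine exchange and stannylation both proceed with retention of alkene geometry, and the silyl ether tolerates t-BuLi at −78 °C.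

Step 9
Reactants: 17 prop-2-yn-1-ol
Product: 19 (Z)-3-iodo-2-methylprop-2-en-1-ol, via alkenylmagnesium alkoxide 18 (not isolated)
Conditions: MeMgBr (2.5 equiv), CuI (10 mol %), THF/Et2O, −10 °C → rt; I2, −10 °C → rt; aq NH4Cl
Reagents that add atoms: methylmagnesium bromide, C[Mg]Br; iodine, II
Why: Copper-catalysed anti-carbomagnesiation of the propargylic alkoxide (Duboudin reaction) gives a chelated (Z)-alkenylmagnesium with methyl on the internal carbon, and iodinolysis with retention fixes iodine cis to the CH2OH group.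

Step 10
Reactants: 19 (Z)-3-iodo-2-methylprop-2-en-1-ol
Product: 20 (Z)-3-iodo-2-methylprop-2-enal
Conditions: MnO2 (15 equiv), CH2Cl2, rt, dark; used at once
Reagents that add atoms: none
Why: Chemoselective allylic oxidation with MnO2 under neutral conditions in the dark keeps the (Z)-iodoalkene geometry.

Step 11
Reactants: 21 pentan-3-one; 22 dimethyl carbonate
Product: 23 methyl 2-methyl-3-oxopentanoate (racemic)
Conditions: NaH (2.2 equiv), dimethyl carbonate (3 equiv), THF, reflux; 1 M HCl
Reagents that add atoms: none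
Why: Claisen-type C-carboxymethylation of the ketone enolate, driven by irreversible deprotonation of the β-keto ester formed.

Step 12
Reactants: 23 methyl 2-methyl-3-oxopentanoate; 24 N-methoxy-N-methylpropanamide
Product: 26 methyl 2,4-dimethyl-3,5-dioxoheptanoate (mixture of diastereomers and tautomers), via dianion 25 (not isolated)
Conditions: NaH (1.1 equiv), THF, 0 °C; n-BuLi (1.05 equiv), 0 °C; 24, −78 → 0 °C; 1 M HCl
Reagents that add atoms: none
Why: Huckin–Weiler dianion chemistry: the more reactive γ-carbanion is acylated, and the stable Weinreb tetrahedral adduct prevents over-addition.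

Step 13
Reactants: 26 methyl 2,4-dimethyl-3,5-dioxoheptanoate
Product: 27 6-ethyl-4-hydroxy-3,5-dimethyl-2H-pyran-2-one
Conditions: DBU (1.5 equiv), toluene, 80 °C; 1 M HCl
Reagents that add atoms: none
Why: Base-mediated lactonisation of the C5 enol oxygen onto the methyl ester gives the aromatic 4-hydroxy-2-pyrone with loss of methanol.

Step 14
Reactants: 27 6-ethyl-4-hydroxy-3,5-dimethyl-2H-pyran-2-one
Product: 28 6-ethyl-2-methoxy-3,5-dimethyl-4H-pyran-4-one
Conditions: MeOTf (1.3 equiv), CH2Cl2, rt; aq NaHCO3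
Reagents that add atoms: methyl trifluoromethanesulfonate, COS(=O)(=O)C(F)(F)F
Why: Regioselective O-methylation: the hard methylating agent attacks the lactone carbonyl oxygen to give a 2-methoxy-4-hydroxypyrylium ion, which loses a proton to form the α-methoxy-γ-pyrone.

Step 15
Reactants: 28 6-ethyl-2-methoxy-3,5-dimethyl-4H-pyran-4-one; 20 (Z)-3-iodo-2-methylprop-2-enal
Product: 30 6-[(4Z)-3-hydroxy-5-iodo-4-methylpent-4-en-2-yl]-2-methoxy-3,5-dimethyl-4H-pyran-4-one (mixture of diastereomers), via lithium dienolate 29 (not isolated)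
Conditions: LiN(SiMe3)2 (1.1 equiv), THF, −78 °C; 20, −78 °C; aq NH4Cl
Reagents that add atoms: none
Why: Vinylogous aldol addition: the 6-ethyl CH2 is the only vinylogously acidic position of the γ-pyrone, and its lithium dienolate adds 1,2 to the enal at −78 °C faster than it attacks the β-iodo position.

Step 16
Reactants: 30 6-[(4Z)-3-hydroxy-5-iodo-4-methylpent-4-en-2-yl]-2-methoxy-3,5-dimethyl-4H-pyran-4-one
Product: 32 6-[(2E,4Z)-5-iodo-4-methylpenta-2,4-dien-2-yl]-2-methoxy-3,5-dimethyl-4H-pyran-4-one, via mesylate 31 (not isolated)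
Conditions: MsCl, Et3N, CH2Cl2, 0 °C; then DBU, rt, dark
Reagents that add atoms: none
Why: Mesylation followed by E1cB elimination through the vinylogous enolate converges both aldol diastereomers on the thermodynamically preferred (E)-trisubstituted alkene, leaving the (Z)-iodoalkene intact.

Step 17
Reactants: 16 tert-butyl{[(3R,4S,5E,7E)-4,6-dimethyl-8-(trimethylstannyl)nona-5,7-dien-3-yl]oxy}dimethylsilane; 32 6-[(2E,4Z)-5-iodo-4-methylpenta-2,4-dien-2-yl]-2-methoxy-3,5-dimethyl-4H-pyran-4-one
Product: 33 6-[(2E,4Z,6E,8E,10S,11R)-11-(TBSO)-4,6,8,10-tetramethyltrideca-2,4,6,8-tetraen-2-yl]-2-methoxy-3,5-dimethyl-4H-pyran-4-one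
Conditions: Pd(PPh3)4 (10 mol %), CuI (20 mol %), CsF (2 equiv), DMF, rt, dark
Reagents that add atoms: none
Why: Stille cross-coupling, promoted by copper iodide and fluoride for the hindered α-methyl alkenylstannane, joins the two fragments with retention of both alkene geometries at a temperature where the tetraene does not yet cyclise.

Step 18
Reactants: 33 the (2E,4Z,6E,8E)-tetraenyl pyrone
Product: 34 6-[(1S,6R)-6-{(2E,4S,5R)-5-(TBSO)-4-methylhept-2-en-2-yl}-1,3,5-trimethylcyclohexa-2,4-dien-1-yl]-2-methoxy-3,5-dimethyl-4H-pyran-4-one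
Conditions: toluene (degassed, BHT), 150 °C, sealed tube, dark; preparative HPLC
Reagents that add atoms: none
Why: Thermal disrotatory 6π-electrocyclisation of the (E,Z,E)-triene puts the two outside groups (pyrone and alkenyl) cis, which fixes the relative ring configuration; the two rotation senses give the (1S,6R) and (1R,6S) rings in a ratio expected to be near 1:1 because the resident stereocentres are remote, and the (1S,6R) diastereomer is isolated by HPLC, its absolute configuration following from the enantiopure side chain.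

Step 19
Reactants: 34 the (1S,6R)-cyclohexadiene silyl ether
Product: 35 6-[(1S,6R)-6-{(2E,4S,5R)-5-hydroxy-4-methylhept-2-en-2-yl}-1,3,5-trimethylcyclohexa-2,4-dien-1-yl]-2-methoxy-3,5-dimethyl-4H-pyran-4-one
Conditions: HF·pyridine, pyridine, THF, 0 °C → rt
Reagents that add atoms: none
Why: Buffered fluoride desilylation removes the silyl group without touching the pyrone, the diene or any stereocentre.

Step 20
Reactants: 35 the (1S,6R)-cyclohexadiene alcohol
Product: 36 2-methoxy-3,5-dimethyl-6-[(1S,6R)-1,3,5-trimethyl-6-{(2E,4S)-4-methyl-5-oxohept-2-en-2-yl}cyclohexa-2,4-dien-1-yl]-4H-pyran-4-one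
Conditions: Dess–Martin periodinane (1.5 equiv), pyridine, CH2Cl2, 0 °C → rt; neutral silica
Reagents that add atoms: none
Why: Dess–Martin oxidation under buffered, near-neutral conditions converts the carbinol into the ethyl ketone without epimerising the adjacent (4S) centre or moving the β,γ-alkene into conjugation.

## Compound list

1 | (R)-but-3-yn-2-ol | C[C@@H](O)C#C | starting material
2 | (R)-but-3-yn-2-yl methanesulfonate | C[C@@H](OS(C)(=O)=O)C#C | intermediate
3 | propanal | CCC=O | starting material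
4 | (P)-buta-1,2-dien-1-ylzinc methanesulfonate | CC([H])=[C@@]=C([H])[Zn]OS(C)(=O)=O | intermediate
5 | (3R,4S)-4-methylhex-5-yn-3-ol | CC[C@@H](O)[C@@H](C)C#C | intermediate
6 | tert-butyldimethyl{[(3R,4S)-4-methylhex-5-yn-3-yl]oxy}silane | CC[C@@H](O[Si](C)(C)C(C)(C)C)[C@@H](C)C#C | intermediate
7 | lithium (3S,4R)-4-(TBSO)-3-methylhex-1-yn-1-ide | CC[C@@H](O[Si](C)(C)C(C)(C)C)[C@@H](C)C#C[Li] | intermediate
8 | tert-butyldimethyl{[(3R,4S)-4-methylhept-5-yn-3-yl]oxy}silane | CC[C@@H](O[Si](C)(C)C(C)(C)C)[C@@H](C)C#CC | intermediate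
9 | chlorobis(cyclopentadienyl)[(2E,4S,5R)-5-(TBSO)-4-methylhept-2-en-2-yl]zirconium | CC[C@@H](O[Si](C)(C)C(C)(C)C)[C@@H](C)/C=C(\C)[Zr](Cl)(C1C=CC=C1)C1C=CC=C1 | intermediate
10 | tert-butyl{[(3R,4S,5E)-6-iodo-4-methylhept-5-en-3-yl]oxy}dimethylsilane | CC[C@@H](O[Si](C)(C)C(C)(C)C)[C@@H](C)/C=C(\C)I | intermediate
11 | propyne | CC#C | starting material
12 | tert-butyl{[(3R,4S,5E)-4,6-dimethylnon-5-en-7-yn-3-yl]oxy}dimethylsilane | CC[C@@H](O[Si](C)(C)C(C)(C)C)[C@@H](C)/C=C(\C)C#CC | intermediate
13 | chlorobis(cyclopentadienyl)[(2E,4E,6S,7R)-7-(TBSO)-4,6-dimethylnona-2,4-dien-2-yl]zirconium | CC[C@@H](O[Si](C)(C)C(C)(C)C)[C@@H](C)/C=C(\C)/C=C(\C)[Zr](Cl)(C1C=CC=C1)C1C=CC=C1 | intermediate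
14 | tert-butyl{[(3R,4S,5E,7E)-8-iodo-4,6-dimethylnona-5,7-dien-3-yl]oxy}dimethylsilane | CC[C@@H](O[Si](C)(C)C(C)(C)C)[C@@H](C)/C=C(\C)/C=C(\C)I | intermediate
15 | [(4E,6S,7R)-7-(TBSO)-4,6-dimethylnona-2,4-dien-2-yl]lithium, lithium trans to C4 across C2=C3 | CC[C@@H](O[Si](C)(C)C(C)(C)C)[C@@H](C)/C=C(\C)/C=C(\C)[Li] | intermediate
16 | tert-butyl{[(3R,4S,5E,7E)-4,6-dimethyl-8-(trimethylstannyl)nona-5,7-dien-3-yl]oxy}dimethylsilane | CC[C@@H](O[Si](C)(C)C(C)(C)C)[C@@H](C)/C=C(\C)/C=C(\C)[Sn](C)(C)C | intermediate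
17 | prop-2-yn-1-ol | OCC#C | starting material
18 | bromomagnesium (2Z)-3-(bromomagnesio)-2-methylprop-2-en-1-olate | Br[Mg]/C=C(/C)CO[Mg]Br | intermediate
19 | (Z)-3-iodo-2-methylprop-2-en-1-ol | I/C=C(/C)CO | intermediate
20 | (Z)-3-iodo-2-methylprop-2-enal | I/C=C(/C)C=O | intermediate
21 | pentan-3-one | CCC(=O)CC | starting material
22 | dimethyl carbonate | COC(=O)OC | starting material
23 | methyl 2-methyl-3-oxopentanoate (racemic) | CCC(=O)C(C)C(=O)OC | intermediate
24 | N-methoxy-N-methylpropanamide | CCC(=O)N(C)OC | starting material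
25 | sodium lithium C2,C4-dianion of methyl 2-methyl-3-oxopentanoate | [Na+].[Li+].C[CH-]C(=O)[C-](C)C(=O)OC | intermediate
26 | methyl 2,4-dimethyl-3,5-dioxoheptanoate (diastereomer mixture) | CCC(=O)C(C)C(=O)C(C)C(=O)OC | intermediate
27 | 6-ethyl-4-hydroxy-3,5-dimethyl-2H-pyran-2-one | CCc1oc(=O)c(C)c(O)c1C | intermediate
28 | 6-ethyl-2-methoxy-3,5-dimethyl-4H-pyran-4-one | CCc1oc(OC)c(C)c(=O)c1C | intermediate
29 | lithium 6-ethylidene-2-methoxy-3,5-dimethyl-6H-pyran-4-olate (exocyclic geometry undefined) | [Li+].CC=C1OC(OC)=C(C)C([O-])=C1C | intermediate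
30 | 6-[(4Z)-3-hydroxy-5-iodo-4-methylpent-4-en-2-yl]-2-methoxy-3,5-dimethyl-4H-pyran-4-one (diastereomer mixture) | COc1oc(C(C)C(O)/C(C)=C\I)c(C)c(=O)c1C | intermediate
31 | (4Z)-5-iodo-2-(6-methoxy-3,5-dimethyl-4-oxo-4H-pyran-2-yl)-4-methylpent-4-en-3-yl methanesulfonate (diastereomer mixture) | COc1oc(C(C)C(OS(C)(=O)=O)/C(C)=C\I)c(C)c(=O)c1C | intermediate
32 | 6-[(2E,4Z)-5-iodo-4-methylpenta-2,4-dien-2-yl]-2-methoxy-3,5-dimethyl-4H-pyran-4-one | COc1oc(/C(C)=C/C(C)=C\I)c(C)c(=O)c1C | intermediate
33 | 6-[(2E,4Z,6E,8E,10S,11R)-11-(TBSO)-4,6,8,10-tetramethyltrideca-2,4,6,8-tetraen-2-yl]-2-methoxy-3,5-dimethyl-4H-pyran-4-one | CC[C@@H](O[Si](C)(C)C(C)(C)C)[C@@H](C)/C=C(\C)/C=C(\C)/C=C(/C)\C=C(/C)c1oc(OC)c(C)c(=O)c1C | intermediate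
34 | 6-[(1S,6R)-6-{(2E,4S,5R)-5-(TBSO)-4-methylhept-2-en-2-yl}-1,3,5-trimethylcyclohexa-2,4-dien-1-yl]-2-methoxy-3,5-dimethyl-4H-pyran-4-one | CC[C@@H](O[Si](C)(C)C(C)(C)C)[C@@H](C)/C=C(\C)[C@@H]1C(C)=CC(C)=C[C@]1(C)c1oc(OC)c(C)c(=O)c1C | intermediate
35 | 6-[(1S,6R)-6-{(2E,4S,5R)-5-hydroxy-4-methylhept-2-en-2-yl}-1,3,5-trimethylcyclohexa-2,4-dien-1-yl]-2-methoxy-3,5-dimethyl-4H-pyran-4-one | CC[C@@H](O)[C@@H](C)/C=C(\C)[C@@H]1C(C)=CC(C)=C[C@]1(C)c1oc(OC)c(C)c(=O)c1C | intermediate
36 | 2-methoxy-3,5-dimethyl-6-[(1S,6R)-1,3,5-trimethyl-6-{(2E,4S)-4-methyl-5-oxohept-2-en-2-yl}cyclohexa-2,4-dien-1-yl]-4H-pyran-4-one | CCC(=O)[C@@H](C)/C=C(\C)[C@@H]1C(C)=CC(C)=C[C@]1(C)c1oc(OC)c(C)c(=O)c1C | target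

## Step count and risks

Total step count: 20.
Longest linear sequence: 12 steps (steps 1–8, then 17–20), which is 0.60 of the total. The pyrone branch (steps 11–16) and the iodoacrolein branch (steps 9–10) run in parallel.

Steps most likely to fail:

**Step 18 (electrocyclisation).** The disrotatory closure fixes the cis relationship of the ring substituents, but the side-chain stereocentres are three bonds from the reacting terminus. The two ring diastereomers are therefore expected in a ratio near 1:1, and their separation as silyl ethers may be poor. The fallback sets out from 34, taken as the unresolved mixture with its (1R,6S) ring diastereomer, and comes back at 35. The mixture is desilylated (HF·pyridine) and the alcohols are acylated with 4-nitrobenzoyl chloride (Et3N, DMAP, CH2Cl2). This gives the crystalline 4-nitrobenzoate ester of 35 F6 beside its ring diastereomer. The two are separated by fractional crystallisation instead of chromatography, and mild methanolysis (K2CO3, MeOH, 0 °C) of pure F6 returns 35.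

**Step 7 (hydrozirconation of the enyne).** Zirconium may not go cleanly to the methyl-bearing terminus, because the alkenyl substituent also stabilises the other regioisomer, and that would scramble the position of the iodine. The fallback sets out from 10 (and uses 32) and comes back at 33, bypassing 12, 14 and 16. Lithium–iodine exchange of 10 (t-BuLi, Et2O, −78 °C) and a DMF quench give (2E,4S,5R)-5-(TBSO)-2,4-dimethylhept-2-enal F1. Corey–Fuchs olefination (CBr4, PPh3, CH2Cl2, 0 °C) gives tert-butyl{[(3R,4S,5E)-8,8-dibromo-4,6-dimethylocta-5,7-dien-3-yl]oxy}dimethylsilane F2. In parallel, 32 is stannylated (Me3SnSnMe3, Pd(PPh3)4, toluene, 60 °C) to 2-methoxy-3,5-dimethyl-6-[(2E,4Z)-4-methyl-5-(trimethylstannyl)penta-2,4-dien-2-yl]-4H-pyran-4-one F3. A trans-selective Stille coupling of F2 with F3 (Pd2(dba)3, tri(2-furyl)phosphine, toluene, rt) replaces only the bromine trans to the chain and gives 6-[(2E,4Z,6Z,8E,10S,11R)-6-bromo-11-(TBSO)-4,8,10-trimethyltrideca-2,4,6,8-tetraen-2-yl]-2-methoxy-3,5-dimethyl-4H-pyran-4-one F4. Negishi methylation of the remaining bromide with retention (Me2Zn, Pd(P(t-Bu)3)2, THF, 0 °C) gives 33. The geometry of that alkene is then set by which bromine reacts first, not by hydrometalation regiochemistry.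

**Step 17 (Stille coupling).** The α-methyl alkenylstannane is hindered, so transmetalation may be slow, and protodestannylation or E/Z scrambling of the light-sensitive polyene may compete. The fallback sets out from 14 and comes back at 33, bypassing 16. Lithiation of 14 (t-BuLi, Et2O, −78 °C) and trapping with 2-isopropoxy-4,4,5,5-tetramethyl-1,3,2-dioxaborolane give 2-[(4E,6S,7R)-7-(TBSO)-4,6-dimethylnona-2,4-dien-2-yl]-4,4,5,5-tetramethyl-1,3,2-dioxaborolane (boron trans to C4, formally 2Z) F5. Suzuki–Miyaura coupling of F5 with 32 (Pd(PPh3)4, TlOEt, THF/H2O, rt, dark) then gives 33 through a boronate pathway that avoids tin and is accelerated by the thallium base.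

## Further compounds

F1 | step 7 | (2E,4S,5R)-5-(TBSO)-2,4-dimethylhept-2-enal | CC[C@@H](O[Si](C)(C)C(C)(C)C)[C@@H](C)/C=C(\C)C=O
F2 | step 7 | tert-butyl{[(3R,4S,5E)-8,8-dibromo-4,6-dimethylocta-5,7-dien-3-yl]oxy}dimethylsilane | CC[C@@H](O[Si](C)(C)C(C)(C)C)[C@@H](C)/C=C(\C)C=C(Br)Br
F3 | step 7 | 2-methoxy-3,5-dimethyl-6-[(2E,4Z)-4-methyl-5-(trimethylstannyl)penta-2,4-dien-2-yl]-4H-pyran-4-one | COc1oc(/C(C)=C/C(C)=C\[Sn](C)(C)C)c(C)c(=O)c1C
F4 | step 7 | 6-[(2E,4Z,6Z,8E,10S,11R)-6-bromo-11-(TBSO)-4,8,10-trimethyltrideca-2,4,6,8-tetraen-2-yl]-2-methoxy-3,5-dimethyl-4H-pyran-4-one | CC[C@@H](O[Si](C)(C)C(C)(C)C)[C@@H](C)/C=C(\C)/C=C(\Br)/C=C(/C)\C=C(/C)c1oc(OC)c(C)c(=O)c1C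
F5 | step 17 | 2-[(4E,6S,7R)-7-(TBSO)-4,6-dimethylnona-2,4-dien-2-yl]-4,4,5,5-tetramethyl-1,3,2-dioxaborolane (boron trans to C4) | CC[C@@H](O[Si](C)(C)C(C)(C)C)[C@@H](C)/C=C(\C)/C=C(\C)B1OC(C)(C)C(C)(C)O1
F6 | step 18 | 4-nitrobenzoate ester of 35 (acylated at the side-chain carbinol, all stereocentres as in 35) | CC[C@@H](OC(=O)c1ccc(cc1)[N+](=O)[O-])[C@@H](C)/C=C(\C)[C@@H]1C(C)=CC(C)=C[C@]1(C)c1oc(OC)c(C)c(=O)c1C
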